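**Strategy.** The labdane core is cut at C3–C4 and C5–C10, so that rings A and B arise together from an acyclic 1,7,9-decatriene by an intramolecular Diels–Alder reaction. In one operation this forms two C–C bonds, both carbocycles and the stereocentres C4, C5 and C10. It exploits the adjacent C4/C5 pair and the C5–C10 ring fusion: the C18 carboxyl cis to H5 is encoded in an (E)-2-methyl-2-enoate (C4=C5), the C10 methyl in an (E)-diene (C10=C1–C2=C3), the trans fusion in the ester-endo transition state. The precursor is a benzyl trienoate whose tether (C6–C9) carries the C8 triethylsilyl ether and the (S)-citronellol-derived C9 side chain, both equatorial in the chair-like tether.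

Key step: step 13

**Remarks on the chemistry**
- Labdane numbering is used (ring A = C1–C5, C10; ring B = C5–C10; α = face of H5, β = face of the C10 methyl). The target is 15-acetoxylabd-8(17)-en-18-oic acid, (4R,5R,9S,10R,13S): the carboxyl is C18 (4α, equatorial, trans to the C10 methyl) and the C4 methyl is axial.
- Stereochemical check: (S)-citronellol delivers 13S, and a syn C8/C9 pair in the triene maps onto the 8α-silyloxy/9β-side-chain (diequatorial) arrangement of the adduct; no structural correction was needed.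
- Design choices for the precursor:
  - A benzyl ester is used at C18, because a simple alkyl ester at the neopentyl C4 position would need forcing cleavage, whereas hydrogenolysis frees the acid in the operation that saturates C1=C2.
  - O15 carries tert-butyldiphenylsilyl, so that the C8 triethylsilyl ether can be removed alone.
  - C8 stays a syn-configured silyl ether until after the cycloaddition, since a C8 ketone or alkene would make H9 doubly activated.
  - The enoate is introduced only after the organoaluminium step.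
- Assumption: compounds 8, 10, 18 and 20 and the Ohira–Bestmann reagent are purchased.

**Route**

Step 1
Reactants: 1 (S)-citronellol
Product: 2 tert-butyl{[(3S)-3,7-dimethyloct-6-en-1-yl]oxy}diphenylsilane
Conditions: TBDPSCl, imidazole, DMF, 0 → 23 °C
Reagents that add atoms: tert-butyl(chloro)diphenylsilane, CC(C)(C)[Si](Cl)(c1ccccc1)c1ccccc1
Why: Imidazole-promoted silylation of a primary alcohol (silyl ether formation) is reliable, and the tert-butyldiphenylsilyl group should survive t-BuLi, TiCl4, i-Bu2AlH, AlMe3 and Me2AlCl and stay on when the C8 triethylsilyl ether is later removed, C13 being untouched.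

Step 2
Reactants: 2 tert-butyl{[(3S)-3,7-dimethyloct-6-en-1-yl]oxy}diphenylsilane
Product: 4 (4S)-6-[(tert-butyldiphenylsilyl)oxy]-4-methylhexan-1-ol, via ozonide 3 (not isolated)
Conditions: O3, CH2Cl2, −78 °C; then NaBH4, MeOH, −78 → 23 °C
Reagents that add atoms: ozone, [O-][O+]=O
Why: Ozonolysis of the electron-rich trisubstituted alkene followed by borohydride reduction of the ozonide in the same flask should give the primary alcohol at C9, the aryl and silyl groups being inert at −78 °C.

Step 3
Reactants: 4 (4S)-6-[(tert-butyldiphenylsilyl)oxy]-4-methylhexan-1-ol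
Product: 5 tert-butyl{[(3S)-6-iodo-3-methylhexyl]oxy}diphenylsilane
Conditions: I2, PPh3, imidazole, CH2Cl2, 0 → 23 °C
Reagents that add atoms: iodine, II
Why: Appel-type iodination converts the primary alcohol into the iodide by SN2 displacement of the oxyphosphonium ion without touching C13.

Step 4
Reactants: 5 tert-butyl{[(3S)-6-iodo-3-methylhexyl]oxy}diphenylsilane
Product: 7 (5S)-7-[(tert-butyldiphenylsilyl)oxy]-5-methylheptanoic acid, via alkyllithium 6 (not isolated)
Conditions: t-BuLi (2.1 equiv), Et2O–pentane, −78 °C; then CO2, −78 → 23 °C; dilute HCl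
Reagents that add atoms: carbon dioxide, O=C=O
Why: Iodine–lithium exchange of a primary iodide with two equivalents of t-BuLi is fast at −78 °C and the alkyllithium is trapped by CO2 (carboxylation), which adds C10 as the carboxyl carbon.

Step 5
Reactants: 7 (5S)-7-[(tert-butyldiphenylsilyl)oxy]-5-methylheptanoic acid; 8 (4S)-4-benzyl-1,3-thiazolidine-2-thione
Product: 9 (4S)-4-benzyl-3-{(5S)-7-[(tert-butyldiphenylsilyl)oxy]-5-methylheptanoyl}-1,3-thiazolidine-2-thione
Conditions: DCC, DMAP (cat.), CH2Cl2, 0 → 23 °C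
Reagents that add atoms: none
Why: Carbodiimide/DMAP coupling (Steglich-type N-acylation) of the acid with the thiazolidinethione NH gives the imide that carries the chiral controller for the aldol step.

Step 6
Reactants: 9 (4S)-4-benzyl-3-{(5S)-7-[(tert-butyldiphenylsilyl)oxy]-5-methylheptanoyl}-1,3-thiazolidine-2-thione; 10 pent-4-enal
Product: 12 syn-aldol adduct (4S)-4-benzyl-3-[(2S,3R)-2-{(3S)-5-[(tert-butyldiphenylsilyl)oxy]-3-methylpentyl}-3-hydroxyhept-6-enoyl]-1,3-thiazolidine-2-thione, via titanium enolate 11 (not isolated)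
Conditions: TiCl4 (1.05 equiv), i-Pr2NEt (1.1 equiv), NMP (1 equiv), CH2Cl2, 0 °C; then 10, 0 °C
Reagents that add atoms: none
Why: Crimmins thiazolidinethione aldol, in which soft enolisation gives the (Z)-chlorotitanium enolate that, in the presence of amine and NMP, reacts through a non-chelated Zimmerman–Traxler chair on the face away from the benzyl group, so that the Evans-syn adduct should form, setting C9 (S) and C8 (R) with the syn relation that later places both substituents equatorial.

Step 7
Reactants: 12 syn-aldol adduct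
Product: 13 (4S)-4-benzyl-3-[(2S,3R)-2-{(3S)-5-[(tert-butyldiphenylsilyl)oxy]-3-methylpentyl}-3-[(triethylsilyl)oxy]hept-6-enoyl]-1,3-thiazolidine-2-thione
Conditions: TESOTf, 2,6-lutidine, CH2Cl2, −78 → 0 °C
Reagents that add atoms: triethylsilyl trifluoromethanesulfonate, CC[Si](CC)(CC)OS(=O)(=O)C(F)(F)F
Why: Silylation of the secondary alcohol with the silyl triflate and a hindered base is fast at low temperature, blocks retro-aldol cleavage and installs the C8 triethylsilyl ether of the cycloaddition precursor.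

Step 8
Reactants: 13 triethylsilyl-protected aldol imide
Product: 14 (2S,3R)-2-{(3S)-5-[(tert-butyldiphenylsilyl)oxy]-3-methylpentyl}-3-[(triethylsilyl)oxy]hept-6-enal
Conditions: i-Bu2AlH, CH2Cl2, −78 °C; aq. potassium sodium tartrate
Reagents that add atoms: none
Why: Hydride reduction of the N-acylthiazolidinethione with i-Bu2AlH stops at the aldehyde because the tetrahedral aluminate persists at −78 °C and releases the thione only on work-up, and the non-basic conditions should leave C9 intact.

Step 9
Reactants: 14 (2S,3R)-2-{(3S)-5-[(tert-butyldiphenylsilyl)oxy]-3-methylpentyl}-3-[(triethylsilyl)oxy]hept-6-enal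
Product: 15 (5R,6R,9S)-11-[(tert-butyldiphenylsilyl)oxy]-6-ethynyl-9-methyl-5-[(triethylsilyl)oxy]undec-1-ene
Conditions: dimethyl (1-diazo-2-oxopropyl)phosphonate, K2CO3, MeOH, 0 → 23 °C
Reagents that add atoms: dimethyl (1-diazo-2-oxopropyl)phosphonate, COP(=O)(OC)C(=[N+]=[N-])C(C)=O
Why: Seyferth–Gilbert homologation with the Ohira–Bestmann reagent converts the aldehyde carbon C10 into the terminal alkyne C10≡C1 under mild carbonate conditions that normally do not epimerise an α-branched β-silyloxy aldehyde.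

Step 10
Reactants: 15 (5R,6R,9S)-11-[(tert-butyldiphenylsilyl)oxy]-6-ethynyl-9-methyl-5-[(triethylsilyl)oxy]undec-1-ene
Product: 17 (5R,6R,9S)-11-[(tert-butyldiphenylsilyl)oxy]-6-[(1E)-1-iodoprop-1-en-2-yl]-9-methyl-5-[(triethylsilyl)oxy]undec-1-ene, via alkenylalane 16 (not isolated)
Conditions: AlMe3 (3 equiv), Cp2ZrCl2 (0.3 equiv), ClCH2CH2Cl, 0 → 23 °C; then I2, THF, −30 → 0 °C
Reagents that add atoms: trimethylaluminium, C[Al](C)C; iodine, II
Why: Negishi zirconium-catalysed carboalumination adds methyl (C20) and aluminium syn across the alkyne with methyl on the internal carbon C10, and iodinolysis of the C1–Al bond with retention should give the (E)-iodoalkene, the isolated terminal alkene reacting much more slowly.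

Step 11
Reactants: 17 (E)-iodoalkene; 18 benzyl methacrylate
Product: 19 benzyl (2E,6R,7R,10S)-12-[(tert-butyldiphenylsilyl)oxy]-7-[(1E)-1-iodoprop-1-en-2-yl]-2,10-dimethyl-6-[(triethylsilyl)oxy]dodec-2-enoate
Conditions: second-generation Hoveyda–Grubbs catalyst (5 mol %), 18 (10 equiv), CH2Cl2, 40 °C
Reagents that add atoms: none
Why: Olefin cross-metathesis between the monosubstituted alkene and the 1,1-disubstituted acrylate, which does not homodimerise, should give the trisubstituted enoate as the thermodynamically preferred (E)-isomer with loss of ethene, the hindered trisubstituted iodoalkene staying out of the catalytic cycle.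

Step 12
Reactants: 19 iodoalkene enoate; 20 tributyl(ethenyl)stannane
Product: 21 benzyl (2E,6R,7R,10S)-12-[(tert-butyldiphenylsilyl)oxy]-2,10-dimethyl-7-[(2E)-penta-2,4-dien-2-yl]-6-[(triethylsilyl)oxy]dodec-2-enoate
Conditions: Pd2(dba)3 (2.5 mol %), AsPh3 (10 mol %), CuI (10 mol %), DMF, 23 °C
Reagents that add atoms: none
Why: Stille coupling of the alkenyl iodide with the vinylstannane proceeds with retention of the C10=C1 geometry under neutral conditions that tolerate the enoate and both silyl ethers, completing the (E)-diene.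

Step 13
Reactants: 21 benzyl (E,E)-trienoate
Product: 22 benzyl 15-[(tert-butyldiphenylsilyl)oxy]-8α-[(triethylsilyl)oxy]-17-norlabd-1-en-18-oate (trans-fused; 4α-CO2Bn, 5α-H, 9α-H, 10β-CH3, 13S)
Conditions: Me2AlCl (2 equiv), CH2Cl2, −78 → −10 °C; aq. NaHCO3
Reagents that add atoms: none
Why: Complexation of the benzyl ester by Me2AlCl lowers the enoate LUMO, and a concerted but asynchronous [4+2] cycloaddition (Lewis-acid-promoted intramolecular Diels–Alder reaction of a 1,7,9-decatrienoate, a well-known reaction type) joins C5 to C10 and C3 to C4. Ring A (C10, C1, C2, C3, C4, C5) closes as the new cyclohexene of the cycloaddition itself, and ring B (C5–C10) closes in the same event as a six-membered carbocycle through the four-carbon tether C6–C9. Suprafacial addition carries the E geometry of C4=C5 into the adduct, so that at C4 the methyl ends cis to C6 and the ester cis to H5, while the (E)-diene makes C9 the outside and the C10 methyl the inside substituent, so that C9 ends cis to the endo groups and the methyl cis to C6. The trans relation of H5 and the C10 methyl follows from the transition state with the aluminium-bound ester endo and the tether anti to the diene, and the absolute sense follows from the chair-like tether in which the C9 side chain and the C8 triethylsilyloxy group are both equatorial, so that only one diene face is reached. The step therefore needs endo over exo and one π-face; it is run cold because the fully substituted diene terminus C10 carries a Z-methyl that could undergo a 1,5-hydrogen shift under forcing thermal conditions, and Me2AlCl also scavenges protons that would cleave the silyl ethers.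

Step 14
Reactants: 22 Diels–Alder adduct
Product: 24 8α-hydroxy-15-[(tert-butyldiphenylsilyl)oxy]-17-norlabdan-18-oic acid, via acid triethylsilyl ether 23 (not isolated)
Conditions: H2 (1 atm), 10 % Pd/C, EtOAc–MeOH, 23 °C; filter; then PPTS (0.2 equiv), MeOH, 23 °C
Reagents that add atoms: none
Why: Heterogeneous hydrogenation saturates the cis-disubstituted C1=C2 bond (no stereocentre results) and hydrogenolyses the benzyl ester at the O–CH2Ph bond, remote from the hindered C4 carbonyl, after which mild acid methanolysis removes the secondary triethylsilyl group and leaves the tert-butyldiphenylsilyl ether.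

Step 15
Reactants: 24 8α-hydroxy acid
Product: 25 15-[(tert-butyldiphenylsilyl)oxy]-8-oxo-17-norlabdan-18-oic acid
Conditions: Dess–Martin periodinane, CH2Cl2, 23 °C
Reagents that add atoms: none
Why: Dess–Martin oxidation converts the secondary C8 alcohol into the ketone under near-neutral conditions that tolerate the free carboxylic acid and do not endanger C9.

Step 16
Reactants: 25 8-keto acid
Product: 26 15-[(tert-butyldiphenylsilyl)oxy]labd-8(17)-en-18-oic acid
Conditions: Ph3PCH3Br, KOt-Bu (excess), THF, 0 → 65 °C; aq. NH4Cl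
Reagents that add atoms: methyltriphenylphosphonium bromide, C[P+](c1ccccc1)(c1ccccc1)c1ccccc1.[Br-]
Why: Wittig methylenation with excess non-stabilised ylide (one equivalent is spent on the carboxylic acid) converts the hindered C8 ketone into the exocyclic alkene C8=C17, and because the equatorial C9 side chain is the thermodynamically preferred epimer the basic medium should not change C9.

Step 17
Reactants: 26 silyl-protected methylene acid
Product: 27 15-hydroxylabd-8(17)-en-18-oic acid
Conditions: Bu4NF, THF, 23 °C; dilute HCl wash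
Reagents that add atoms: none
Why: Fluoride-induced cleavage of the silicon–oxygen bond (desilylation) frees the primary C15 alcohol without affecting the alkene or the carboxyl group.

Step 18
Reactants: 27 15-hydroxylabd-8(17)-en-18-oic acid
Product: 28 15-acetoxylabd-8(17)-en-18-oic acid (target)
Conditions: Ac2O, pyridine, DMAP (cat.), CH2Cl2, 23 °C; then H2O
Reagents that add atoms: acetic anhydride, CC(=O)OC(C)=O
Why: DMAP-catalysed acetylation esterifies the primary alcohol, while any mixed anhydride formed at the hindered C18 carboxyl is hydrolysed back to the acid in the aqueous work-up.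

**Compound list**

1 | (S)-citronellol, (3S)-3,7-dimethyloct-6-en-1-ol | C[C@@H](CCC=C(C)C)CCO | starting material
2 | tert-butyl{[(3S)-3,7-dimethyloct-6-en-1-yl]oxy}diphenylsilane | C[C@@H](CCC=C(C)C)CCO[Si](c1ccccc1)(c1ccccc1)C(C)(C)C | intermediate
3 | ozonide of 2, 3-{(3S)-5-[(tert-butyldiphenylsilyl)oxy]-3-methylpentyl}-5,5-dimethyl-1,2,4-trioxolane | C[C@@H](CCC1OOC(C)(C)O1)CCO[Si](c1ccccc1)(c1ccccc1)C(C)(C)C | intermediate (not isolated)
4 | (4S)-6-[(tert-butyldiphenylsilyl)oxy]-4-methylhexan-1-ol | C[C@@H](CCCO)CCO[Si](c1ccccc1)(c1ccccc1)C(C)(C)C | intermediate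
5 | tert-butyl{[(3S)-6-iodo-3-methylhexyl]oxy}diphenylsilane | C[C@@H](CCCI)CCO[Si](c1ccccc1)(c1ccccc1)C(C)(C)C | intermediate
6 | {(4S)-6-[(tert-butyldiphenylsilyl)oxy]-4-methylhexyl}lithium | C[C@@H](CCC[Li])CCO[Si](c1ccccc1)(c1ccccc1)C(C)(C)C | intermediate (not isolated)
7 | (5S)-7-[(tert-butyldiphenylsilyl)oxy]-5-methylheptanoic acid | C[C@@H](CCCC(=O)O)CCO[Si](c1ccccc1)(c1ccccc1)C(C)(C)C | intermediate
8 | (4S)-4-benzyl-1,3-thiazolidine-2-thione | S=C1N[C@@H](Cc2ccccc2)CS1 | starting material
9 | (4S)-4-benzyl-3-{(5S)-7-[(tert-butyldiphenylsilyl)oxy]-5-methylheptanoyl}-1,3-thiazolidine-2-thione | C[C@@H](CCCC(=O)N1C(=S)SC[C@@H]1Cc1ccccc1)CCO[Si](c1ccccc1)(c1ccccc1)C(C)(C)C | intermediate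
10 | pent-4-enal | C=CCCC=O | starting material
11 | trichlorotitanium (Z)-enolate of 9 | C[C@@H](CC/C=C(\O[Ti](Cl)(Cl)Cl)N1C(=S)SC[C@@H]1Cc1ccccc1)CCO[Si](c1ccccc1)(c1ccccc1)C(C)(C)C | intermediate (not isolated)
12 | (4S)-4-benzyl-3-[(2S,3R)-2-{(3S)-5-[(tert-butyldiphenylsilyl)oxy]-3-methylpentyl}-3-hydroxyhept-6-enoyl]-1,3-thiazolidine-2-thione (syn aldol; C9 S, C8 R) | O[C@@H]([C@@H](C(=O)N1C(=S)SC[C@@H]1Cc1ccccc1)CC[C@H](C)CCO[Si](c1ccccc1)(c1ccccc1)C(C)(C)C)CCC=C | intermediate
13 | (4S)-4-benzyl-3-[(2S,3R)-2-{(3S)-5-[(tert-butyldiphenylsilyl)oxy]-3-methylpentyl}-3-[(triethylsilyl)oxy]hept-6-enoyl]-1,3-thiazolidine-2-thione | CC[Si](CC)(CC)O[C@@H]([C@@H](C(=O)N1C(=S)SC[C@@H]1Cc1ccccc1)CC[C@H](C)CCO[Si](c1ccccc1)(c1ccccc1)C(C)(C)C)CCC=C | intermediate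
14 | (2S,3R)-2-{(3S)-5-[(tert-butyldiphenylsilyl)oxy]-3-methylpentyl}-3-[(triethylsilyl)oxy]hept-6-enal | CC[Si](CC)(CC)O[C@@H]([C@@H](C=O)CC[C@H](C)CCO[Si](c1ccccc1)(c1ccccc1)C(C)(C)C)CCC=C | intermediate
15 | (5R,6R,9S)-11-[(tert-butyldiphenylsilyl)oxy]-6-ethynyl-9-methyl-5-[(triethylsilyl)oxy]undec-1-ene | CC[Si](CC)(CC)O[C@@H]([C@@H](C#C)CC[C@H](C)CCO[Si](c1ccccc1)(c1ccccc1)C(C)(C)C)CCC=C | intermediate
16 | (E)-alkenyldimethylalane from syn-methylalumination of 15 (Al on C1, CH3 on C10) | CC[Si](CC)(CC)O[C@@H]([C@@H](/C(C)=C/[Al](C)C)CC[C@H](C)CCO[Si](c1ccccc1)(c1ccccc1)C(C)(C)C)CCC=C | intermediate (not isolated)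
17 | (5R,6R,9S)-11-[(tert-butyldiphenylsilyl)oxy]-6-[(1E)-1-iodoprop-1-en-2-yl]-9-methyl-5-[(triethylsilyl)oxy]undec-1-ene | CC[Si](CC)(CC)O[C@@H]([C@@H](/C(C)=C/I)CC[C@H](C)CCO[Si](c1ccccc1)(c1ccccc1)C(C)(C)C)CCC=C | intermediate
18 | benzyl methacrylate (benzyl 2-methylprop-2-enoate) | C=C(C)C(=O)OCc1ccccc1 | starting material
19 | benzyl (2E,6R,7R,10S)-12-[(tert-butyldiphenylsilyl)oxy]-7-[(1E)-1-iodoprop-1-en-2-yl]-2,10-dimethyl-6-[(triethylsilyl)oxy]dodec-2-enoate | CC[Si](CC)(CC)O[C@@H]([C@@H](/C(C)=C/I)CC[C@H](C)CCO[Si](c1ccccc1)(c1ccccc1)C(C)(C)C)CC/C=C(\C)C(=O)OCc1ccccc1 | intermediate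
20 | tributyl(ethenyl)stannane | C=C[Sn](CCCC)(CCCC)CCCC | starting material
21 | benzyl (2E,6R,7R,10S)-12-[(tert-butyldiphenylsilyl)oxy]-2,10-dimethyl-7-[(2E)-penta-2,4-dien-2-yl]-6-[(triethylsilyl)oxy]dodec-2-enoate (Diels–Alder precursor) | CC[Si](CC)(CC)O[C@@H]([C@@H](/C(C)=C/C=C)CC[C@H](C)CCO[Si](c1ccccc1)(c1ccccc1)C(C)(C)C)CC/C=C(\C)C(=O)OCc1ccccc1 | intermediate
22 | benzyl 15-[(tert-butyldiphenylsilyl)oxy]-8α-[(triethylsilyl)oxy]-17-norlabd-1-en-18-oate (trans-fused; 5α-H, 9α-H, 10β-CH3, 13S) | CC[Si](CC)(CC)O[C@@H]1CC[C@@H]2[C@](C)(C=CC[C@@]2(C)C(=O)OCc2ccccc2)[C@H]1CC[C@H](C)CCO[Si](c1ccccc1)(c1ccccc1)C(C)(C)C | intermediate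
23 | 15-[(tert-butyldiphenylsilyl)oxy]-8α-[(triethylsilyl)oxy]-17-norlabdan-18-oic acid | CC[Si](CC)(CC)O[C@@H]1CC[C@@H]2[C@](C)(CCC[C@@]2(C)C(=O)O)[C@H]1CC[C@H](C)CCO[Si](c1ccccc1)(c1ccccc1)C(C)(C)C | intermediate (not isolated)
24 | 8α-hydroxy-15-[(tert-butyldiphenylsilyl)oxy]-17-norlabdan-18-oic acid | O[C@@H]1CC[C@@H]2[C@](C)(CCC[C@@]2(C)C(=O)O)[C@H]1CC[C@H](C)CCO[Si](c1ccccc1)(c1ccccc1)C(C)(C)C | intermediate
25 | 15-[(tert-butyldiphenylsilyl)oxy]-8-oxo-17-norlabdan-18-oic acid | O=C1CC[C@@H]2[C@](C)(CCC[C@@]2(C)C(=O)O)[C@H]1CC[C@H](C)CCO[Si](c1ccccc1)(c1ccccc1)C(C)(C)C | intermediate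
26 | 15-[(tert-butyldiphenylsilyl)oxy]labd-8(17)-en-18-oic acid | C=C1CC[C@@H]2[C@](C)(CCC[C@@]2(C)C(=O)O)[C@H]1CC[C@H](C)CCO[Si](c1ccccc1)(c1ccccc1)C(C)(C)C | intermediate
27 | 15-hydroxylabd-8(17)-en-18-oic acid | C=C1CC[C@@H]2[C@](C)(CCC[C@@]2(C)C(=O)O)[C@H]1CC[C@H](C)CCO | intermediate
28 | 15-acetoxylabd-8(17)-en-18-oic acid, (1R,4aR,5S,8aR)-5-[(3S)-5-acetoxy-3-methylpentyl]-1,4a-dimethyl-6-methylidenedecahydronaphthalene-1-carboxylic acid | C=C1CC[C@@H]2[C@](C)(CCC[C@@]2(C)C(=O)O)[C@H]1CC[C@H](C)CCOC(C)=O | target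

**Step count.** Total: 18 steps. Longest linear sequence: 18 steps, from (S)-citronellol (1) to 28.

**Steps most likely to fail, with fallbacks**

Step 13 (cycloaddition). The enoate may add too slowly to the diene, whose terminus C10 is fully substituted, so that endo or facial selectivity erodes or the Lewis acid isomerises the diene before ring closure. The fallback changes the dienophile to the more reactive enal. Starting from 21, i-Bu2AlH (CH2Cl2, −78 °C) should reduce the ester to the allylic alcohol F1, and MnO2 (CH2Cl2) should oxidise it to the (E)-2-methyl enal F2. With Me2AlCl at −78 °C this should cyclise through the same chair-like, carbonyl-endo transition state to the adduct aldehyde F3. Pinnick oxidation (NaClO2, NaH2PO4, 2-methylbut-2-ene, t-BuOH–H2O) should give the ene acid F4. Hydrogenation of F4 under the conditions of step 14 gives 23, where the route is rejoined, and desilylation in the same flask leads on to 24.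

Step 11 (cross-metathesis). The terminal alkene may homodimerise, turnover with the 1,1-disubstituted acrylate may be slow, or the ruthenium carbene may be diverted towards the iodoalkene. The fallback builds the enoate by carbonyl olefination. Starting from 17, OsO4 (cat.), NaIO4 and 2,6-lutidine in dioxane–H2O (Lemieux–Johnson cleavage) should cleave only the monosubstituted alkene to the aldehyde F5. The stabilised ylide is made from benzyl 2-bromopropanoate and PPh3 through the phosphonium bromide F6, which aqueous NaOH converts into the ylide F7. Wittig reaction of F5 with F7 (toluene, 80 °C) should give the (E)-enoate 19, where the route is rejoined.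

Step 16 (methylenation). The ylide may enolise the hindered C8 ketone faster than it adds, leaving ketone behind or letting C9 equilibrate. The fallback is a Peterson olefination. Starting from 25, excess Me3SiCH2Li with CeCl3 (THF, −78 °C) should add to the carbonyl as a weakly basic organocerium reagent to give the β-hydroxysilane F8 (either C8 epimer serves). KH in THF should then effect syn-elimination to 26, where the route is rejoined.

**Further compounds**

F1 | step 13 | (2E,6R,7R,10S)-12-[(tert-butyldiphenylsilyl)oxy]-2,10-dimethyl-7-[(2E)-penta-2,4-dien-2-yl]-6-[(triethylsilyl)oxy]dodec-2-en-1-ol | CC[Si](CC)(CC)O[C@@H]([C@@H](/C(C)=C/C=C)CC[C@H](C)CCO[Si](c1ccccc1)(c1ccccc1)C(C)(C)C)CC/C=C(\C)CO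
F2 | step 13 | (2E,6R,7R,10S)-12-[(tert-butyldiphenylsilyl)oxy]-2,10-dimethyl-7-[(2E)-penta-2,4-dien-2-yl]-6-[(triethylsilyl)oxy]dodec-2-enal | CC[Si](CC)(CC)O[C@@H]([C@@H](/C(C)=C/C=C)CC[C@H](C)CCO[Si](c1ccccc1)(c1ccccc1)C(C)(C)C)CC/C=C(\C)C=O
F3 | step 13 | 15-[(tert-butyldiphenylsilyl)oxy]-8α-[(triethylsilyl)oxy]-17-norlabd-1-en-18-al | CC[Si](CC)(CC)O[C@@H]1CC[C@@H]2[C@](C)(C=CC[C@@]2(C)C=O)[C@H]1CC[C@H](C)CCO[Si](c1ccccc1)(c1ccccc1)C(C)(C)C
F4 | step 13 | 15-[(tert-butyldiphenylsilyl)oxy]-8α-[(triethylsilyl)oxy]-17-norlabd-1-en-18-oic acid | CC[Si](CC)(CC)O[C@@H]1CC[C@@H]2[C@](C)(C=CC[C@@]2(C)C(=O)O)[C@H]1CC[C@H](C)CCO[Si](c1ccccc1)(c1ccccc1)C(C)(C)C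
F5 | step 11 | (4R,5R,8S)-10-[(tert-butyldiphenylsilyl)oxy]-5-[(1E)-1-iodoprop-1-en-2-yl]-8-methyl-4-[(triethylsilyl)oxy]decanal | CC[Si](CC)(CC)O[C@@H]([C@@H](/C(C)=C/I)CC[C@H](C)CCO[Si](c1ccccc1)(c1ccccc1)C(C)(C)C)CCC=O
F6 | step 11 | [1-(benzyloxy)-1-oxopropan-2-yl]triphenylphosphonium bromide (racemic) | CC(C(=O)OCc1ccccc1)[P+](c1ccccc1)(c1ccccc1)c1ccccc1.[Br-]
F7 | step 11 | benzyl 2-(triphenylphosphoranylidene)propanoate | CC(C(=O)OCc1ccccc1)=P(c1ccccc1)(c1ccccc1)c1ccccc1
F8 | step 16 | 8-hydroxy-8-[(trimethylsilyl)methyl]-15-[(tert-butyldiphenylsilyl)oxy]-17-norlabdan-18-oic acid (C8 configuration not fixed) | C[Si](C)(C)CC1(O)CC[C@@H]2[C@](C)(CCC[C@@]2(C)C(=O)O)[C@H]1CC[C@H](C)CCO[Si](c1ccccc1)(c1ccccc1)C(C)(C)C
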